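## Retrosynthetic overview

1. Presumed biosynthesis: oxidised piceatannol is captured at C-8 (the carbon that couples in oligostilbene biosynthesis) and then, as the para-quinone methide, at C-7 by a styryl polyketide 3-oxo acid whose carboxyl carbon leaves as CO2.
2. 15 ⇐ 12: loss of acetone and CO2 from a dioxinone (masked 3-oxo acid) fused at C1–C7 of the cycloheptenone.
3. 12 ⇐ 10: the only ring, closed last at C6–C7 (7-exo) by the dioxinone carbon on the quinone methide formed by enantioselective C5-protonation of the stilbene; this sets C5 and C6.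
4. 10 ⇐ 7 + 8: C4–C5 bond by radical alkylation of piceatannol at C-8.
5. 7 ⇐ 6 ⇐ 1 + 2: allylic bromination; vinylogous aldol/dehydration.

Assumption: the sense of induction of the chiral acid in step 4 cannot be predicted; the catalyst antipode that gives (5S,6S) is chosen after the first run. The alkene isomers of 10 are expected to converge under the acid (not proven).

## Route

Step 1
Reactants: 1 2,2,6-trimethyl-4H-1,3-dioxin-4-one; 2 (E)-4-phenylbut-3-en-2-one
Product: 6 2,2-dimethyl-6-[(1E,3E)-2-methyl-4-phenylbuta-1,3-dien-1-yl]-4H-1,3-dioxin-4-one, via lithium dienolate 3 (not isolated), via lithium aldolate 4 (not isolated), via tertiary mesylate 5 (not isolated)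
Conditions: LiN(iPr)2 (LDA), THF, −78 °C; 2; MsCl, −78 to 0 °C; DBU, 0 °C to rt
Reagents that add atoms: none
Why: Vinylogous aldol 1,2-addition of the γ-lithiated dioxinone to the ketone, then E1cB-type elimination of the tertiary mesylate through the acidic CH2 next to the dioxinone, gives the fully conjugated triene; no stereocentre is kept.

Step 2
Reactants: 6 2,2-dimethyl-6-[(1E,3E)-2-methyl-4-phenylbuta-1,3-dien-1-yl]-4H-1,3-dioxin-4-one
Product: 7 6-[(1Z,3E)-2-(bromomethyl)-4-phenylbuta-1,3-dien-1-yl]-2,2-dimethyl-4H-1,3-dioxin-4-one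
Conditions: NBS (1.05 equiv), AIBN (5 mol %), PhCF3, 80 °C
Reagents that add atoms: N-bromosuccinimide (NBS), O=C1CCC(=O)N1Br
Why: Wohl–Ziegler allylic bromination, since the methyl group carries the only allylic C–H bonds and its delocalised radical takes bromine at the unhindered terminus; no stereocentre is formed.

Step 3
Reactants: 7 6-[(1Z,3E)-2-(bromomethyl)-4-phenylbuta-1,3-dien-1-yl]-2,2-dimethyl-4H-1,3-dioxin-4-one; 8 piceatannol (4-[(E)-2-(3,5-dihydroxyphenyl)ethenyl]benzene-1,2-diol, 1.2 equiv)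
Product: 10 6-[(1E,3E)-2-[(2E)-3-(3,4-dihydroxyphenyl)-2-(3,5-dihydroxyphenyl)prop-2-en-1-yl]-4-phenylbuta-1,3-dien-1-yl]-2,2-dimethyl-4H-1,3-dioxin-4-one, via quinone methide 9 (not isolated)
Conditions: Ir(ppy)3 [tris(2-phenylpyridinato)iridium] (1 mol %), 2,6-lutidine, degassed MeCN, blue LEDs, rt
Reagents that add atoms: none
Why: Photoredox radical–polar crossover (Heck-type) alkylation, in which excited Ir(ppy)3 reduces the allylic bromide, the allyl radical adds through its CH2 end to C-8 of piceatannol to give the 4-hydroxybenzyl radical, oxidation by the oxidised photocatalyst gives quinone methide 9, and lutidine tautomerises it to the achiral stilbene 10, so no stereocentre survives.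

Step 4
Reactants: 10 6-[(1E,3E)-2-[(2E)-3-(3,4-dihydroxyphenyl)-2-(3,5-dihydroxyphenyl)prop-2-en-1-yl]-4-phenylbuta-1,3-dien-1-yl]-2,2-dimethyl-4H-1,3-dioxin-4-one
Product: 12 (5S,6S)-5-(3,4-dihydroxyphenyl)-6-(3,5-dihydroxyphenyl)-2,2-dimethyl-8-[(E)-2-phenylethenyl]-6,7-dihydro-5H-cyclohepta[d][1,3]dioxin-4-one, via protonated quinone methide 11 (not isolated)
Conditions: confined chiral imidodiphosphorimidate (IDPi) Brønsted acid (5 mol %), CHCl3–HFIP (20:1), −20 °C
Reagents that add atoms: none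
Why: Proposed new method: the chiral acid reversibly protonates the stilbene carbon that bears the 3,5-dihydroxyphenyl group to give a 4-hydroxybenzyl cation/chiral anion pair (11), and its cationic carbon is attacked 7-exo by the enol-ether carbon C-5 of the dioxinone, the only nucleophilic carbon, so the five-membered closure open to a free ketone dienol is excluded; with both aryl groups pseudo-equatorial, C-5 (S) is fixed by Curtin–Hammett selection of one protonation face and C-6 (S, trans) in the C–C bond formation, the closest known reactions being chiral phosphoric acid catalysed 1,6-additions to para-quinone methides generated in situ and IDPi-catalysed asymmetric intramolecular hydrofunctionalisation of olefins.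

Step 5
Reactants: 12 (5S,6S)-5-(3,4-dihydroxyphenyl)-6-(3,5-dihydroxyphenyl)-2,2-dimethyl-8-[(E)-2-phenylethenyl]-6,7-dihydro-5H-cyclohepta[d][1,3]dioxin-4-one
Product: 15 (5S,6S)-6-(3,4-dihydroxyphenyl)-5-(3,5-dihydroxyphenyl)-3-[(E)-2-phenylethenyl]cyclohept-2-en-1-one (CNP0400050.1), via acyl ketene 13 (not isolated), via oxo acid 14 (not isolated)
Conditions: 1,4-dioxane–H2O (10:1), 110 °C, sealed tube, argon
Reagents that add atoms: none
Why: Thermal retro-hetero-Diels–Alder of the dioxinone releases acetone and an acyl ketene that water converts to the 3-oxo acid, which decarboxylates under the same neutral conditions; C-5 and C-6 are not enolisable and are untouched.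

## Compound list

1 | 2,2,6-trimethyl-4H-1,3-dioxin-4-one | CC1=CC(=O)OC(C)(C)O1 | starting material
2 | (E)-4-phenylbut-3-en-2-one (benzalacetone) | CC(=O)/C=C/c1ccccc1 | starting material
3 | lithium 2,2-dimethyl-6-methylidene-6H-1,3-dioxin-4-olate | [Li]OC1=CC(=C)OC(C)(C)O1 | intermediate (not isolated)
4 | lithium (3E)-1-(2,2-dimethyl-4-oxo-4H-1,3-dioxin-6-yl)-2-methyl-4-phenylbut-3-en-2-olate (racemic) | [Li]OC(C)(CC1=CC(=O)OC(C)(C)O1)/C=C/c1ccccc1 | intermediate (not isolated)
5 | (3E)-1-(2,2-dimethyl-4-oxo-4H-1,3-dioxin-6-yl)-2-methyl-4-phenylbut-3-en-2-yl methanesulfonate (racemic) | CS(=O)(=O)OC(C)(CC1=CC(=O)OC(C)(C)O1)/C=C/c1ccccc1 | intermediate (not isolated)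
6 | 2,2-dimethyl-6-[(1E,3E)-2-methyl-4-phenylbuta-1,3-dien-1-yl]-4H-1,3-dioxin-4-one | CC1(C)OC(=O)C=C(O1)/C=C(\C)/C=C/c1ccccc1 | intermediate
7 | 6-[(1Z,3E)-2-(bromomethyl)-4-phenylbuta-1,3-dien-1-yl]-2,2-dimethyl-4H-1,3-dioxin-4-one | CC1(C)OC(=O)C=C(O1)/C=C(\CBr)/C=C/c1ccccc1 | intermediate
8 | piceatannol, 4-[(E)-2-(3,5-dihydroxyphenyl)ethenyl]benzene-1,2-diol | Oc1cc(O)cc(/C=C/c2ccc(O)c(O)c2)c1 | starting material
9 | 6-[(1E,3E)-2-[2-(3,5-dihydroxyphenyl)-3-(3-hydroxy-4-oxocyclohexa-2,5-dien-1-ylidene)propyl]-4-phenylbuta-1,3-dien-1-yl]-2,2-dimethyl-4H-1,3-dioxin-4-one (racemic quinone methide) | CC1(C)OC(=O)C=C(O1)/C=C(/C=C/c1ccccc1)CC(C=C1C=CC(=O)C(O)=C1)c1cc(O)cc(O)c1 | intermediate (not isolated)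
10 | 6-[(1E,3E)-2-[(2E)-3-(3,4-dihydroxyphenyl)-2-(3,5-dihydroxyphenyl)prop-2-en-1-yl]-4-phenylbuta-1,3-dien-1-yl]-2,2-dimethyl-4H-1,3-dioxin-4-one (major alkene isomer shown) | CC1(C)OC(=O)C=C(O1)/C=C(/C=C/c1ccccc1)C/C(=C\c1ccc(O)c(O)c1)c1cc(O)cc(O)c1 | intermediate
11 | 6-[(1E,3E)-2-[(2S)-2-(3,5-dihydroxyphenyl)-3-(3-hydroxy-4-oxocyclohexa-2,5-dien-1-ylidene)propyl]-4-phenylbuta-1,3-dien-1-yl]-2,2-dimethyl-4H-1,3-dioxin-4-one, present as its O-protonated ion pair with the catalyst anion | CC1(C)OC(=O)C=C(O1)/C=C(/C=C/c1ccccc1)C[C@H](c1cc(O)cc(O)c1)C=C1C=CC(=O)C(O)=C1 | intermediate (not isolated)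
12 | (5S,6S)-5-(3,4-dihydroxyphenyl)-6-(3,5-dihydroxyphenyl)-2,2-dimethyl-8-[(E)-2-phenylethenyl]-6,7-dihydro-5H-cyclohepta[d][1,3]dioxin-4-one (dioxinone fused at C1–C7 of the target ring) | CC1(C)OC(=O)C2=C(O1)C=C(/C=C/c1ccccc1)C[C@H](c1cc(O)cc(O)c1)[C@H]2c1ccc(O)c(O)c1 | intermediate
13 | (3S,4S)-3-(3,4-dihydroxyphenyl)-4-(3,5-dihydroxyphenyl)-2-(oxomethylidene)-6-[(E)-2-phenylethenyl]cyclohept-6-en-1-one (acyl ketene) | O=C=C1C(=O)C=C(/C=C/c2ccccc2)C[C@H](c2cc(O)cc(O)c2)[C@H]1c1ccc(O)c(O)c1 | intermediate (not isolated)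
14 | (6S,7R)-7-(3,4-dihydroxyphenyl)-6-(3,5-dihydroxyphenyl)-2-oxo-4-[(E)-2-phenylethenyl]cyclohept-3-ene-1-carboxylic acid (C-1 epimers) | O=C1C=C(/C=C/c2ccccc2)C[C@H](c2cc(O)cc(O)c2)[C@@H](c2ccc(O)c(O)c2)C1C(O)=O | intermediate (not isolated)
15 | (5S,6S)-6-(3,4-dihydroxyphenyl)-5-(3,5-dihydroxyphenyl)-3-[(E)-2-phenylethenyl]cyclohept-2-en-1-one (CNP0400050.1) | O=C1C=C(/C=C/c2ccccc2)C[C@H](c2cc(O)cc(O)c2)[C@@H](c2ccc(O)c(O)c2)C1 | target

## Count and risks

Total step count: 5. Longest linear sequence: 5 steps (1/2 → 6 → 7 → 10 → 12 → 15); piceatannol 8 enters at step 3.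

**Step 4** is the most likely to fail. The dioxinone carbon may be too weak a nucleophile, the polyphenol may be poorly soluble in the non-basic medium the acid needs, the skipped diene may drift into conjugation, and ee/dr are unproven. The fallback changes nucleophile and activation mode. It sets out from 10, which is heated in toluene with allyl alcohol (110 °C) to give the acyl ketene F1, trapped as the allyl 3-oxo ester F2. A quinine- or quinidine-derived squaramide (bifunctional tertiary amine/hydrogen-bond donor, 10 mol %, THF–toluene, 0 °C; the pseudoenantiomer that gives the 6S,7R ester) then C-protonates the catecholate to the quinone methide inside the chiral pocket and lets the 3-oxo ester enolate close the ring, giving the cycloheptenone ester F3. Pd(PPh3)4 and morpholine remove the allyl group, and the route is rejoined at 14, which loses CO2 to 15.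

**Step 3** is second. The free catechol can be oxidised to the ortho-quinone by the oxidised photocatalyst, donate hydrogen atoms to the allyl radical, or be O-allylated by 7. The fallback removes the catechol from the coupling. It sets out from 7 and commercial resveratrol F4 under the same photoredox conditions, passing through the quinone methide F5 to the 4-hydroxyphenyl triene F6. 2-Iodoxybenzoic acid (IBX, MeOH, −25 °C) then hydroxylates F6 ortho to the 4-hydroxyl group via the ortho-quinone F7, which Na2S2O4 reduces in the same pot; the route is rejoined at 10.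

**Step 2** is third. Ionic bromination at C-5 of the dioxinone or bromine addition to the diene may compete with the allylic pathway. The fallback replaces radical bromination by oxidation and substitution. It sets out from 6: SeO2 (cat.)/t-BuOOH in CH2Cl2 oxidises the allylic methyl group to the allylic alcohol F8, and CBr4/PPh3 converts F8 to the bromide; the route is rejoined at 7.

## Further compounds

F1 | step 4 | (4E,6E)-5-[(2E)-3-(3,4-dihydroxyphenyl)-2-(3,5-dihydroxyphenyl)prop-2-en-1-yl]-7-phenylhepta-1,4,6-triene-1,3-dione (acyl ketene, not isolated) | O=C=CC(=O)/C=C(/C=C/c1ccccc1)C/C(=C\c1ccc(O)c(O)c1)c1cc(O)cc(O)c1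
F2 | step 4 | prop-2-en-1-yl (4E,6E)-5-[(2E)-3-(3,4-dihydroxyphenyl)-2-(3,5-dihydroxyphenyl)prop-2-en-1-yl]-3-oxo-7-phenylhepta-4,6-dienoate | C=CCOC(=O)CC(=O)/C=C(/C=C/c1ccccc1)C/C(=C\c1ccc(O)c(O)c1)c1cc(O)cc(O)c1
F3 | step 4 | prop-2-en-1-yl (6S,7R)-7-(3,4-dihydroxyphenyl)-6-(3,5-dihydroxyphenyl)-2-oxo-4-[(E)-2-phenylethenyl]cyclohept-3-ene-1-carboxylate (C-1 epimers) | C=CCOC(=O)C1C(=O)C=C(/C=C/c2ccccc2)C[C@H](c2cc(O)cc(O)c2)[C@H]1c1ccc(O)c(O)c1
F4 | step 3 | resveratrol, 5-[(E)-2-(4-hydroxyphenyl)ethenyl]benzene-1,3-diol (purchased) | Oc1ccc(/C=C/c2cc(O)cc(O)c2)cc1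
F5 | step 3 | 6-[(1E,3E)-2-[2-(3,5-dihydroxyphenyl)-3-(4-oxocyclohexa-2,5-dien-1-ylidene)propyl]-4-phenylbuta-1,3-dien-1-yl]-2,2-dimethyl-4H-1,3-dioxin-4-one (racemic quinone methide, not isolated) | CC1(C)OC(=O)C=C(O1)/C=C(/C=C/c1ccccc1)CC(C=C1C=CC(=O)C=C1)c1cc(O)cc(O)c1
F6 | step 3 | 6-[(1E,3E)-2-[(2E)-2-(3,5-dihydroxyphenyl)-3-(4-hydroxyphenyl)prop-2-en-1-yl]-4-phenylbuta-1,3-dien-1-yl]-2,2-dimethyl-4H-1,3-dioxin-4-one | CC1(C)OC(=O)C=C(O1)/C=C(/C=C/c1ccccc1)C/C(=C\c1ccc(O)cc1)c1cc(O)cc(O)c1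
F7 | step 3 | 4-[(1E)-2-(3,5-dihydroxyphenyl)-3-[(1E)-1-(2,2-dimethyl-4-oxo-4H-1,3-dioxin-6-yl)-4-phenylbuta-1,3-dien-2-yl]prop-1-en-1-yl]cyclohexa-3,5-diene-1,2-dione (ortho-quinone, not isolated) | CC1(C)OC(=O)C=C(O1)/C=C(/C=C/c1ccccc1)C/C(=C\C1=CC(=O)C(=O)C=C1)c1cc(O)cc(O)c1
F8 | step 2 | 6-[(1Z,3E)-2-(hydroxymethyl)-4-phenylbuta-1,3-dien-1-yl]-2,2-dimethyl-4H-1,3-dioxin-4-one | CC1(C)OC(=O)C=C(O1)/C=C(\CO)/C=C/c1ccccc1
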